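A direct plan would buy all four six-membered rings (A = para-phenylene, B = phenol ring, C = meta-phenylene, D = quinone, carried as its dimethyl ether) and make both diaryl ethers by SNAr of phenoxides on fluorobenzaldehydes, one of them the hindered 2-fluoro-3,6-dimethoxybenzaldehyde A1.
It would close the 18-membered ring of the resulting dialdehyde A2 by McMurry coupling at the ring A–CH2CH2–ring D bridge, hydrogenate to the trimethyl ether A3, demethylate with BBr3 to the triol A4 and oxidise the hydroquinone last.
Its weakest step would be the reductive carbonyl macrocyclisation: only dilution would favour the 18-membered ring over pinacols and oligomers, and it would be run on the fully assembled chain.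
Next would be the global demethylation followed by the oxidation: they add no skeletal bond, would be run on the most precious material, and the air-sensitive triol A4 carries an ortho-aryloxyphenol that would have to survive the oxidant.
Third would be the SNAr on A1: its fluoride is flanked by CHO and OMe and deactivated by two donors, so forcing basic conditions would be needed on an aldehyde.

Plan of the new route
The retrosynthesis cuts ring D first, at its two C(=O)–CH bonds, to a macrocyclic cyclobutenedione plus an ethynyl unit. It then cuts the vinylic C–O bond between the four-membered ring and ring C (ring closure), the four-ring–CH2 bond (alkyllithium + squarate), the B–C bridge (Sonogashira) and the A–O–B ether (Ullmann).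
The enabling feature: in ring D the C(OAr)=C(CH2) double bond and its two flanking C=O carbons are the four carbons of a 3-alkyl-4-aryloxycyclobutene-1,2-dione. The remaining CH=CH is unsubstituted, so it is an ethyne unit and it does not matter which carbonyl it attacks.
Ring order: rings A–C and the four-membered ring are bought. The 18-membered ring is closed on the cyclobutenedione by addition–elimination of the single free phenol (ring C). Ring D arises last, by strain-release ring expansion, directly at the quinone oxidation level.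
So no carbonyl coupling closes the ring, no methyl ether or hydroquinone ever exists (no BBr3, no oxidant), and no deactivated fluoroarene undergoes SNAr.
Key step: step 11

Assumption: the target has no stereocentre and its 18-membered ring is taken as conformationally mobile, so it is achiral and "single enantiomer" needs no stereocontrol; the carbinol centres made in steps 7 and 10 are racemic and are destroyed again.
Compounds 1, 2, 5 and 10 and all reagents are taken to be catalogue chemicals.

Step 1
Reactants: 1 4-(benzyloxy)-3-bromobenzaldehyde; 2 4-(2-hydroxyethyl)phenol (tyrosol)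
Product: 3 4-(benzyloxy)-3-[4-(2-hydroxyethyl)phenoxy]benzaldehyde
Conditions: CuI (10 mol%), picolinic acid (20 mol%), K3PO4, DMSO, 90 °C, Ar
Reagents that add atoms: none
Why: Ullmann-type Cu(I)-catalysed diaryl ether synthesis with a ligand suited to ortho-substituted aryl bromides; phosphate deprotonates only the phenol, so the primary alcohol does not couple, and the non-enolisable aldehyde and the benzyl ether are inert.

Step 2
Reactants: 3 4-(benzyloxy)-3-[4-(2-hydroxyethyl)phenoxy]benzaldehyde
Product: 4 2-{4-[2-(benzyloxy)-5-ethynylphenoxy]phenyl}ethanol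
Conditions: dimethyl (1-diazo-2-oxopropyl)phosphonate, K2CO3, MeOH, rt
Reagents that add atoms: dimethyl (1-diazo-2-oxopropyl)phosphonate, CC(=O)C(=[N+]=[N-])P(=O)(OC)OC
Why: Seyferth–Gilbert homologation in its Ohira–Bestmann form turns the aryl aldehyde into the terminal alkyne under carbonate/methanol, which the free alcohol, the benzyl ether and the diaryl ether tolerate.

Step 3
Reactants: 4 2-{4-[2-(benzyloxy)-5-ethynylphenoxy]phenyl}ethanol; 5 1-bromo-3-(methoxymethoxy)benzene
Product: 6 2-{4-[2-(benzyloxy)-5-{[3-(methoxymethoxy)phenyl]ethynyl}phenoxy]phenyl}ethanol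
Conditions: PdCl2(PPh3)2 (3 mol%), CuI (3 mol%), Et3N–DMF, 80 °C, degassed
Reagents that add atoms: none
Why: Sonogashira coupling joins ring C and completes the two carbons of the B–C bridge; the MOM acetal, the benzyl ether and the free alcohol tolerate Pd/Cu/amine.

Step 4
Reactants: 6 2-{4-[2-(benzyloxy)-5-{[3-(methoxymethoxy)phenyl]ethynyl}phenoxy]phenyl}ethanol
Product: 7 2-[4-(2-hydroxyethyl)phenoxy]-4-{2-[3-(methoxymethoxy)phenyl]ethyl}phenol
Conditions: H2 (1–3 atm), 10% Pd/C, EtOAc–EtOH, rt
Reagents that add atoms: none
Why: Heterogeneous catalytic hydrogenation saturates the diarylalkyne to the CH2CH2 bridge and removes the benzyl ether by hydrogenolysis in the same operation, leaving the MOM acetal and the diaryl ether untouched.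

Step 5
Reactants: 7 2-[4-(2-hydroxyethyl)phenoxy]-4-{2-[3-(methoxymethoxy)phenyl]ethyl}phenol
Product: 8 2-[4-(2-iodoethyl)phenoxy]-4-{2-[3-(methoxymethoxy)phenyl]ethyl}phenol
Conditions: PPh3 and I2 (premixed), imidazole, CH2Cl2, 0 °C → rt
Reagents that add atoms: iodine, II
Why: Appel iodination converts only the primary alcohol, because an aryl C–O bond cannot be displaced, and the imidazole buffer protects the MOM acetal.

Step 6
Reactants: 8 2-[4-(2-iodoethyl)phenoxy]-4-{2-[3-(methoxymethoxy)phenyl]ethyl}phenol
Product: 9 {2-[4-(2-iodoethyl)phenoxy]-4-{2-[3-(methoxymethoxy)phenyl]ethyl}phenoxy}triisopropylsilane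
Conditions: TIPSCl, imidazole, DMAP (cat.), CH2Cl2, rt
Reagents that add atoms: triisopropylsilyl chloride, CC(C)[Si](Cl)(C(C)C)C(C)C
Why: Imidazole-promoted silylation gives an aryl silyl ether on ring B that is stable to tert-butyllithium, trifluoroacetic acid and acid chloride formation but is cleaved by fluoride at the end.

Step 7
Reactants: 9 {2-[4-(2-iodoethyl)phenoxy]-4-{2-[3-(methoxymethoxy)phenyl]ethyl}phenoxy}triisopropylsilane; 10 3,4-di-tert-butoxycyclobut-3-ene-1,2-dione (di-tert-butyl squarate)
Product: 12 2,3-di-tert-butoxy-4-hydroxy-4-[2-(4-{5-[2-(3-(methoxymethoxy)phenyl)ethyl]-2-(triisopropylsilyloxy)phenoxy}phenyl)ethyl]cyclobut-2-en-1-one (racemic), via 2-(4-{5-[2-(3-(methoxymethoxy)phenyl)ethyl]-2-(triisopropylsilyloxy)phenoxy}phenyl)ethyllithium 11 (not isolated)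
Conditions: t-BuLi (2.1 equiv), Et2O–pentane, −78 °C; then 10, THF, −78 °C; sat. NH4Cl
Reagents that add atoms: none
Why: Lithium–iodine exchange gives the primary alkyllithium faster than any ortho-metalation, and its 1,2-addition to a carbonyl of the symmetrical squarate at −78 °C is the standard entry to 3-substituted cyclobutenediones; the carbinol centre is racemic and is erased in step 8.

Step 8
Reactants: 12 the squarate 1,2-adduct
Product: 14 3-hydroxy-4-[2-(4-{5-[2-(3-hydroxyphenyl)ethyl]-2-(triisopropylsilyloxy)phenoxy}phenyl)ethyl]cyclobut-3-ene-1,2-dione (seco acid), via 3-tert-butoxy-4-[2-(4-{5-[2-(3-(methoxymethoxy)phenyl)ethyl]-2-(triisopropylsilyloxy)phenoxy}phenyl)ethyl]cyclobut-3-ene-1,2-dione 13 (not isolated)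
Conditions: TFA–CH2Cl2 (1:4), anisole (scavenger), H2O (2 equiv), 0 °C → rt
Reagents that add atoms: none
Why: Acid ionises the carbinol to an alkoxy-stabilised cyclobutenyl cation that loses tert-butyl to give the tert-butoxy dione, and the same acid then cleaves the second tert-butyl group (to the vinylogous acid) and the MOM acetal, while the hindered aryl triisopropylsilyl ether survives.

Step 9
Reactants: 14 the seco acid
Product: 16 macrocyclic cyclobut-3-ene-1,2-dione (18-membered ring; C4 carries the CH2CH2–ring A arm, C3 the ring C oxygen; ring B as its TIPS ether), via 3-chloro-4-[2-(4-{5-[2-(3-hydroxyphenyl)ethyl]-2-(triisopropylsilyloxy)phenoxy}phenyl)ethyl]cyclobut-3-ene-1,2-dione 15 (not isolated)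
Conditions: (COCl)2 (1.2 equiv), DMF (cat.), CH2Cl2, 0 °C; evaporate; CH2Cl2 (1 mM), i-Pr2NEt (3 equiv) by syringe pump, rt
Reagents that add atoms: none
Why: The vinylogous acid becomes its chloride and the ring C phenol, the only free nucleophile, displaces chloride by addition–elimination once base is fed in at high dilution, i.e. the phenolysis of a squaric acid chloride run like an acid chloride macrolactonisation; the roughly 90° splay of the two exocyclic bonds of the cyclobutene eases the 18-membered closure.

Step 10
Reactants: 16 the macrocyclic cyclobutenedione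
Product: 17 macrocyclic 4-ethynyl-4-hydroxycyclobut-2-en-1-one (C2 carries the CH2CH2–ring A arm, C3 the ring C oxygen; racemic; ring B as its TIPS ether)
Conditions: HC≡CMgBr (0.5 M in THF, 2 equiv), THF, −78 → −40 °C; sat. NH4Cl at −78 °C
Reagents that add atoms: ethynylmagnesium bromide, C#C[Mg]Br
Why: 1,2-Addition of the acetylide Grignard reagent to the ketone-like carbonyl next to the aryloxy-bearing carbon should outrun conjugate displacement of the aryloxide at low temperature, as in organometallic additions to alkoxycyclobutenediones; the carbinol centre is racemic and is erased in step 11, and addition at the other carbonyl would lead to the same quinone.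

Step 11
Reactants: 17 the macrocyclic ethynyl carbinol
Product: 18 O-triisopropylsilylmarchantinquinone
Conditions: degassed p-xylene (5 mM), 138 °C
Reagents that add atoms: none
Why: Heating opens the cyclobutenone by conrotatory 4π-electrocyclic ring opening (OH outward, ethynyl inward) to a (2-ethynylethenyl)ketene, whose ketene carbon bonds to the alkyne terminus to give a σ,π-diradical that becomes the quinone by transfer of the hydroxyl hydrogen to the new ring CH; this is the Moore rearrangement of 4-alkynyl-4-hydroxycyclobutenones, driven by release of four-ring strain. Ring D is the only ring closed, by six-membered closure between the former C1 (ketene) carbon and the terminal alkyne carbon, and no bond of the 18-membered ring is touched. No stereocentre is formed and the racemic carbinol centre of 17 is erased. The step needs six- rather than five-membered closure of the diradical (quinone, not alkylidenecyclopentenedione), which the unsubstituted alkyne terminus secures because the competing exocyclic vinyl radical would carry no stabilising group, and it needs outward rotation of OH (inward rotation would give a butenolide), which the donor hydroxyl provides. The placement of OAr and CH2 needs no control, since both sit on the cyclobutene C=C and the CH=CH unit is unsubstituted. The silylated ring B, the diaryl ethers and the benzylic CH2 groups should be inert to neutral heating at high dilution.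

Step 12
Reactants: 18 O-triisopropylsilylmarchantinquinone
Product: 19 marchantinquinone
Conditions: TBAF (1.2 equiv), AcOH (1.5 equiv), THF, 0 °C
Reagents that add atoms: none
Why: Acetic-acid-buffered fluoride cleaves the aryl silyl ether by Si–F bond formation, and the buffer keeps the medium non-basic so that the quinone and its vinylogous aryl ester should survive.

Compound list
1 | 4-(benzyloxy)-3-bromobenzaldehyde | O=Cc1ccc(OCc2ccccc2)c(Br)c1 | starting material
2 | 4-(2-hydroxyethyl)phenol (tyrosol) | OCCc1ccc(O)cc1 | starting material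
3 | 4-(benzyloxy)-3-[4-(2-hydroxyethyl)phenoxy]benzaldehyde | O=Cc1ccc(OCc2ccccc2)c(Oc2ccc(CCO)cc2)c1 | intermediate
4 | 2-{4-[2-(benzyloxy)-5-ethynylphenoxy]phenyl}ethanol | C#Cc1ccc(OCc2ccccc2)c(Oc2ccc(CCO)cc2)c1 | intermediate
5 | 1-bromo-3-(methoxymethoxy)benzene | COCOc1cccc(Br)c1 | starting material
6 | 2-{4-[2-(benzyloxy)-5-{[3-(methoxymethoxy)phenyl]ethynyl}phenoxy]phenyl}ethanol | COCOc1cccc(C#Cc2ccc(OCc3ccccc3)c(Oc3ccc(CCO)cc3)c2)c1 | intermediate
7 | 2-[4-(2-hydroxyethyl)phenoxy]-4-{2-[3-(methoxymethoxy)phenyl]ethyl}phenol | COCOc1cccc(CCc2ccc(O)c(Oc3ccc(CCO)cc3)c2)c1 | intermediate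
8 | 2-[4-(2-iodoethyl)phenoxy]-4-{2-[3-(methoxymethoxy)phenyl]ethyl}phenol | COCOc1cccc(CCc2ccc(O)c(Oc3ccc(CCI)cc3)c2)c1 | intermediate
9 | {2-[4-(2-iodoethyl)phenoxy]-4-{2-[3-(methoxymethoxy)phenyl]ethyl}phenoxy}triisopropylsilane | COCOc1cccc(CCc2ccc(O[Si](C(C)C)(C(C)C)C(C)C)c(Oc3ccc(CCI)cc3)c2)c1 | intermediate
10 | 3,4-di-tert-butoxycyclobut-3-ene-1,2-dione (di-tert-butyl squarate) | CC(C)(C)OC1=C(OC(C)(C)C)C(=O)C1=O | starting material
11 | 2-(4-{5-[2-(3-(methoxymethoxy)phenyl)ethyl]-2-(triisopropylsilyloxy)phenoxy}phenyl)ethyllithium | COCOc1cccc(CCc2ccc(O[Si](C(C)C)(C(C)C)C(C)C)c(Oc3ccc(CC[Li])cc3)c2)c1 | intermediate (not isolated)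
12 | 2,3-di-tert-butoxy-4-hydroxy-4-[2-(4-{5-[2-(3-(methoxymethoxy)phenyl)ethyl]-2-(triisopropylsilyloxy)phenoxy}phenyl)ethyl]cyclobut-2-en-1-one (racemic) | COCOc1cccc(CCc2ccc(O[Si](C(C)C)(C(C)C)C(C)C)c(Oc3ccc(CCC4(O)C(=O)C(OC(C)(C)C)=C4OC(C)(C)C)cc3)c2)c1 | intermediate
13 | 3-tert-butoxy-4-[2-(4-{5-[2-(3-(methoxymethoxy)phenyl)ethyl]-2-(triisopropylsilyloxy)phenoxy}phenyl)ethyl]cyclobut-3-ene-1,2-dione | COCOc1cccc(CCc2ccc(O[Si](C(C)C)(C(C)C)C(C)C)c(Oc3ccc(CCC4=C(OC(C)(C)C)C(=O)C4=O)cc3)c2)c1 | intermediate (not isolated)
14 | 3-hydroxy-4-[2-(4-{5-[2-(3-hydroxyphenyl)ethyl]-2-(triisopropylsilyloxy)phenoxy}phenyl)ethyl]cyclobut-3-ene-1,2-dione (seco acid) | Oc1cccc(CCc2ccc(O[Si](C(C)C)(C(C)C)C(C)C)c(Oc3ccc(CCC4=C(O)C(=O)C4=O)cc3)c2)c1 | intermediate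
15 | 3-chloro-4-[2-(4-{5-[2-(3-hydroxyphenyl)ethyl]-2-(triisopropylsilyloxy)phenoxy}phenyl)ethyl]cyclobut-3-ene-1,2-dione | Oc1cccc(CCc2ccc(O[Si](C(C)C)(C(C)C)C(C)C)c(Oc3ccc(CCC4=C(Cl)C(=O)C4=O)cc3)c2)c1 | intermediate (not isolated)
16 | macrocyclic 3-aryloxy-4-alkylcyclobut-3-ene-1,2-dione (18-membered ring, ring B O-TIPS) | O=C1C(=O)C2=C1CCc1ccc(cc1)Oc1cc(ccc1O[Si](C(C)C)(C(C)C)C(C)C)CCc1cccc(c1)O2 | intermediate
17 | macrocyclic 2-alkyl-3-aryloxy-4-ethynyl-4-hydroxycyclobut-2-en-1-one (racemic, ring B O-TIPS) | C#CC1(O)C(=O)C2=C1Oc1cccc(c1)CCc1ccc(O[Si](C(C)C)(C(C)C)C(C)C)c(c1)Oc1ccc(cc1)CC2 | intermediate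
18 | O-triisopropylsilylmarchantinquinone | O=C1C=CC(=O)C2=C1CCc1ccc(cc1)Oc1cc(ccc1O[Si](C(C)C)(C(C)C)C(C)C)CCc1cccc(c1)O2 | intermediate
19 | marchantinquinone (achiral) | O=C1C=CC(=O)C2=C1CCc1ccc(cc1)Oc1cc(ccc1O)CCc1cccc(c1)O2 | target

Total steps: 12. Longest linear sequence: 12 (1 → 19; 2, 5 and 10 enter as bought materials).

Steps most likely to fail

Step 9 (ring closure). Intermolecular acylation could outrun the 18-membered closure, or the phenol could be acylated in the concentrated chloride solution before dilution. The fallback sets out from 12 and returns at 18; it makes ring D first on the open chain and closes the macrocycle on the quinone. Trifluoroacetic anhydride and 2,6-lutidine followed by aqueous work-up would convert 12 into the tert-butoxy dione 13, isolated this time. Ethynylmagnesium bromide would give the open-chain 3-tert-butoxy-4-ethynyl-4-hydroxycyclobutenone F1, and heating in p-xylene the open-chain 2-alkyl-3-tert-butoxy-1,4-benzoquinone F2. Trifluoroacetic acid would remove tert-butyl and MOM to give the hydroxyquinone phenol F3, and oxalyl chloride with catalytic DMF the chloroquinone F4. Hünig's base at 1 mM would then close the ring by addition–elimination of the ring C phenol at the chlorine-bearing quinone carbon to give 18. The same detour would serve if the acetylide of step 10 were to expel the aryloxide, since the carbanion then meets only an alkyl vinylogous ester.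

Step 11 (ring expansion). The diradical could close in the five-membered mode or abstract hydrogen intermolecularly, or the ring could open with OH inward and lactonise. The fallback sets out from 16 and returns at 18; it replaces the diradical pathway by a pericyclic one followed by a separate oxidation. Vinylmagnesium bromide at −78 °C would give the macrocyclic 4-ethenyl-4-hydroxycyclobutenone F5. In toluene at 110 °C this would open to a dienylketene that closes by 6π-electrocyclisation and tautomerises to the silyl-protected hydroquinone F6. Ag2O with MgSO4 in ether would oxidise F6 to 18; because ring B is still silylated, the hydroquinone is the only oxidisable group.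

Step 12 (desilylation). Fluoride or acetate could add to the quinone or displace its aryloxy group. The fallback sets out from 17 and returns at 19; it moves the deprotection ahead of the ring expansion so that fluoride never meets a quinone. Buffered TBAF at 0 °C would convert 17 into the free-phenol ethynyl carbinol F7, and heating F7 in p-xylene at 138 °C would give 19 directly.

Further compounds
F1 | step 9 | open-chain 2-alkyl-3-tert-butoxy-4-ethynyl-4-hydroxycyclobut-2-en-1-one (MOM and TIPS on) | COCOc1cccc(CCc2ccc(O[Si](C(C)C)(C(C)C)C(C)C)c(Oc3ccc(CCC4=C(OC(C)(C)C)C(O)(C#C)C4=O)cc3)c2)c1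
F2 | step 9 | open-chain 2-alkyl-3-tert-butoxy-1,4-benzoquinone (MOM and TIPS on) | COCOc1cccc(CCc2ccc(O[Si](C(C)C)(C(C)C)C(C)C)c(Oc3ccc(CCC4=C(OC(C)(C)C)C(=O)C=CC4=O)cc3)c2)c1
F3 | step 9 | open-chain 2-alkyl-3-hydroxy-1,4-benzoquinone with free ring C phenol (TIPS on) | Oc1cccc(CCc2ccc(O[Si](C(C)C)(C(C)C)C(C)C)c(Oc3ccc(CCC4=C(O)C(=O)C=CC4=O)cc3)c2)c1
F4 | step 9 | open-chain 2-alkyl-3-chloro-1,4-benzoquinone with free ring C phenol (TIPS on) | Oc1cccc(CCc2ccc(O[Si](C(C)C)(C(C)C)C(C)C)c(Oc3ccc(CCC4=C(Cl)C(=O)C=CC4=O)cc3)c2)c1
F5 | step 11 | macrocyclic 2-alkyl-3-aryloxy-4-ethenyl-4-hydroxycyclobut-2-en-1-one (ring B O-TIPS) | C=CC1(O)C(=O)C2=C1Oc1cccc(c1)CCc1ccc(O[Si](C(C)C)(C(C)C)C(C)C)c(c1)Oc1ccc(cc1)CC2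
F6 | step 11 | O-triisopropylsilyl hydroquinone corresponding to 18 | Oc1ccc(O)c2c1CCc1ccc(cc1)Oc1cc(ccc1O[Si](C(C)C)(C(C)C)C(C)C)CCc1cccc(c1)O2
F7 | step 12 | macrocyclic 2-alkyl-3-aryloxy-4-ethynyl-4-hydroxycyclobut-2-en-1-one with free ring B phenol | C#CC1(O)C(=O)C2=C1Oc1cccc(c1)CCc1ccc(O)c(c1)Oc1ccc(cc1)CC2
A1 | direct plan | 2-fluoro-3,6-dimethoxybenzaldehyde | COc1ccc(OC)c(C=O)c1F
A2 | direct plan | 2-(3-{2-[3-(4-formylphenoxy)-4-methoxyphenyl]ethyl}phenoxy)-3,6-dimethoxybenzaldehyde (seco dialdehyde) | COc1ccc(CCc2cccc(Oc3c(C=O)c(OC)ccc3OC)c2)cc1Oc1ccc(C=O)cc1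
A3 | direct plan | macrocyclic bis(bibenzyl) trimethyl ether | COc1ccc2cc1Oc1ccc(cc1)CCc1c(OC)ccc(OC)c1Oc1cccc(CC2)c1
A4 | direct plan | macrocyclic hydroquinone triol | Oc1ccc2cc1Oc1ccc(cc1)CCc1c(O)ccc(O)c1Oc1cccc(CC2)c1
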